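**Retrosynthetic overview**
- Last bond: the central C3–C4 single bond of the penta-2,4-dienyl linker, made by an oxidative Heck coupling of a 6-vinyl bromo-oxane (ring A) with an (E)-alkenylboronate carried by the bromohydrin cyclohexane (ring B).
- Ring A (O1, C2 with its gem-dimethyl group, C3–Br, C4H2, C5H2, C6 with methyl and vinyl) is a folded (R)-linalool: O1/C6 is its tertiary carbinol, already in the right configuration, and C2=C3 is its prenyl alkene. This 1,5 relationship of a hydroxyl to a trisubstituted alkene with a gem-dimethyl terminus lets one anti bromo-etherification make O1–C2 and C3–Br together.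
- Ring B is never closed: it is (S)-limonene. Its trans-diaxial 1,2-diol gives the cis bromohydrin by SN2 inversion at C2; ozonolysis and a boron-Wittig reaction turn the isopropenyl group into the alkenylboronate.
- Ring order: ring B from the chiral pool; ring A closed in step 7, the only and final ring closure of the skeleton; union in step 8.

Key step: step 7

Assumption: the SMILES places Br and OH cis on the cyclohexane (Br equatorial, OH axial, both cis to the C4 side chain); this is taken literally, so the bromide is introduced by SN2 inversion of the trans-diaxial diol and not by bromohydrin formation, which would give the trans isomer.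

**Route**

Step 1
Reactants: 1 (S)-(−)-limonene
Product: 2 (4S)-limonene 1,2-oxide, mixture of the cis and trans epoxides
Conditions: mCPBA (1.0 equiv), CH2Cl2, 0 °C
Reagents that add atoms: 3-chloroperoxybenzoic acid, OOC(=O)c1cccc(Cl)c1
Why: Prilezhaev epoxidation should take the electron-rich trisubstituted ring alkene ahead of the 1,1-disubstituted isopropenyl group; no facial control is needed because both epoxide diastereomers converge in step 2, and C4 is untouched.

Step 2
Reactants: 2 (4S)-limonene 1,2-oxide, mixture of the cis and trans epoxides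
Product: 3 (1R,2R,4S)-1-methyl-4-(prop-1-en-2-yl)cyclohexane-1,2-diol
Conditions: 1% aq. H2SO4, THF, 0 °C → 25 °C
Reagents that add atoms: water, O
Why: Acid-catalysed epoxide hydrolysis follows the trans-diaxial opening rule, so water should attack C2 of one epoxide and C1 of the other with inversion and both should give the same diol with 1-OH axial and cis to the isopropenyl group and 2-OH axial and trans to it.

Step 3
Reactants: 3 (1R,2R,4S)-1-methyl-4-(prop-1-en-2-yl)cyclohexane-1,2-diol
Product: 4 (1R,2R,5S)-2-hydroxy-2-methyl-5-(prop-1-en-2-yl)cyclohexyl chloromethanesulfonate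
Conditions: ClCH2SO2Cl (1.2 equiv), pyridine, CH2Cl2, 0 °C
Reagents that add atoms: chloromethanesulfonyl chloride, ClCS(Cl)(=O)=O
Why: Sulfonylation should be selective for the secondary hydroxyl over the tertiary one and leaves all stereocentres untouched; the chloromethanesulfonate is chosen as a more reactive leaving group for displacement at a hindered secondary carbon.

Step 4
Reactants: 4 (1R,2R,5S)-2-hydroxy-2-methyl-5-(prop-1-en-2-yl)cyclohexyl chloromethanesulfonate
Product: 5 (1R,2S,4S)-2-bromo-1-methyl-4-(prop-1-en-2-yl)cyclohexan-1-ol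
Conditions: LiBr (5 equiv), DMF, 60 °C
Reagents that add atoms: lithium bromide, [Li+].[Br-]
Why: SN2 (Finkelstein-type) displacement of the axial sulfonate by bromide with inversion should turn the (2R) C–O centre into the (2S) C–Br centre, i.e. the equatorial bromide cis to the axial tertiary hydroxyl; bromide is too weakly basic to deprotonate the hydroxyl for epoxide closure, and the equatorial product is far less prone to a second exchange than the axial sulfonate.

Step 5
Reactants: 5 (1R,2S,4S)-2-bromo-1-methyl-4-(prop-1-en-2-yl)cyclohexan-1-ol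
Product: 7 1-[(1S,3S,4R)-3-bromo-4-hydroxy-4-methylcyclohexyl]ethan-1-one, via secondary ozonide 6 (not isolated)
Conditions: O3, CH2Cl2, −78 °C; then Me2S, −78 → 25 °C
Reagents that add atoms: ozone, O=[O+][O-]
Why: Ozonolysis with reductive work-up cleaves the only alkene to the methyl ketone; the ring stereocentres are not involved and the acetyl group stays in its preferred equatorial position.

Step 6
Reactants: 7 1-[(1S,3S,4R)-3-bromo-4-hydroxy-4-methylcyclohexyl]ethan-1-one
Product: 9 (1R,2S,4S)-2-bromo-1-methyl-4-[(E)-1-(4,4,5,5-tetramethyl-1,3,2-dioxaborolan-2-yl)prop-1-en-2-yl]cyclohexan-1-ol, via dilithium β-boryl alkoxide 8 (not isolated)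
Conditions: CH2(Bpin)2 (2.3 equiv), LiTMP (2.3 equiv), THF, 0 °C; then 7, −78 → 25 °C; H2O
Reagents that add atoms: bis[(pinacolato)boryl]methane, C(B1OC(C)(C)C(C)(C)O1)B1OC(C)(C)C(C)(C)O1
Why: Boron-Wittig olefination: the lithiated gem-diboronate (its first equivalent deprotonates the tertiary hydroxyl) adds to the ketone and syn B–O elimination with the remaining boryl group anti to the bulkier cyclohexyl substituent should give the (E)-trisubstituted alkenylboronate; the equatorial bromide on the locked chair has no anti-periplanar hydrogen for E2, so the ring stereocentres should survive.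

Step 7
Reactants: 10 (R)-(−)-linalool
Product: 11 (3S,6R)-3-bromo-6-ethenyl-2,2,6-trimethyloxane
Conditions: chiral 3,3′-diaryl-BINOL-derived N-triflylthiophosphoramide (10 mol%, the antipode matched to Si-face delivery at C6 of 10), 1,3-dibromo-5,5-dimethylhydantoin (0.55 equiv), toluene, −78 °C
Reagents that add atoms: 1,3-dibromo-5,5-dimethylhydantoin, CC1(C)C(=O)N(Br)C(=O)N1Br
Why: Proposed new method: a chiral Lewis base (the thiophosphoramide sulfur) takes Br+ from the N-bromohydantoin and passes it to the electron-rich C6=C7 prenyl alkene of 10 while the tertiary hydroxyl attacks C7 anti to the developing C6–Br bond, so that the O1–C2 and C3–Br bonds of the oxane form in one anti addition. The closest known reaction types are the achiral 6-endo bromo-etherification of δ-hydroxy trisubstituted alkenes and the Lewis-base-catalysed enantioselective bromonium-initiated cyclisation of terminal prenyl groups; what is new is catalyst control of the bromonium face in an ether-forming closure beside an existing stereocentre. The ring closes in the 6-endo-trig mode through a chair-like transition state with bromine equatorial. C6 of the oxane is the untouched carbinol carbon of (R)-linalool, and the new C3 stereocentre (3S) is set by the catalyst antipode that delivers bromine to the Si face of linalool C6. The step needs chemo-, regio- and facial selectivity: the monosubstituted, oxygen-deactivated vinyl group is inert beside the trisubstituted alkene and the gem-dimethyl terminus directs Markovnikov 6-endo rather than 5-exo attack, but the substrate cannot secure the face (its methyl and vinyl groups are of similar size and 1,4-remote), which is why reagent control is proposed.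

Step 8
Reactants: 9 (1R,2S,4S)-2-bromo-1-methyl-4-[(E)-1-(4,4,5,5-tetramethyl-1,3,2-dioxaborolan-2-yl)prop-1-en-2-yl]cyclohexan-1-ol (1.5 equiv); 11 (3S,6R)-3-bromo-6-ethenyl-2,2,6-trimethyloxane
Product: 12 (1R,2S,4S)-2-bromo-4-[(2E,4E)-5-[(2R,5S)-5-bromo-2,6,6-trimethyloxan-2-yl]penta-2,4-dien-2-yl]-1-methylcyclohexan-1-ol
Conditions: Pd(OAc)2 (10 mol%), 1,2-bis(phenylsulfinyl)ethane (10 mol%), 2,6-dimethyl-1,4-benzoquinone (2 equiv), AcOH (4 equiv), 1,4-dioxane, 25 °C
Reagents that add atoms: none
Why: Oxidative Heck (boron-Heck) vinylation under divalent palladium: the alkenyl group of 9 passes from boron to palladium and adds to the CH2 terminus of the vinyl group of 11, and because C6 of the oxane is quaternary the only β-hydrogen lies on the new C–C side, so β-hydride elimination should give the conjugated (E)-alkene while the (E)-geometry of the boronate is carried over and no stereocentre, hydroxyl or secondary bromide is touched.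

**Compound list**
1 | (S)-(−)-limonene, (4S)-1-methyl-4-(prop-1-en-2-yl)cyclohex-1-ene | CC(=C)[C@H]1CCC(C)=CC1 | starting material
2 | (4S)-limonene 1,2-oxide, (4S)-1-methyl-4-(prop-1-en-2-yl)-7-oxabicyclo[4.1.0]heptane, mixture of both epoxide diastereomers | CC(=C)[C@H]1CCC2(C)OC2C1 | intermediate
3 | (1R,2R,4S)-1-methyl-4-(prop-1-en-2-yl)cyclohexane-1,2-diol (trans-diaxial diol) | CC(=C)[C@H]1CC[C@@](C)(O)[C@H](O)C1 | intermediate
4 | (1R,2R,5S)-2-hydroxy-2-methyl-5-(prop-1-en-2-yl)cyclohexyl chloromethanesulfonate | CC(=C)[C@H]1CC[C@@](C)(O)[C@H](OS(=O)(=O)CCl)C1 | intermediate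
5 | (1R,2S,4S)-2-bromo-1-methyl-4-(prop-1-en-2-yl)cyclohexan-1-ol | CC(=C)[C@H]1CC[C@@](C)(O)[C@@H](Br)C1 | intermediate
6 | secondary ozonide, 3-[(1S,3S,4R)-3-bromo-4-hydroxy-4-methylcyclohexyl]-3-methyl-1,2,4-trioxolane (not isolated; both epimers at the trioxolane carbon) | CC1(OCOO1)[C@H]2CC[C@@](C)(O)[C@@H](Br)C2 | intermediate
7 | 1-[(1S,3S,4R)-3-bromo-4-hydroxy-4-methylcyclohexyl]ethan-1-one | CC(=O)[C@H]1CC[C@@](C)(O)[C@@H](Br)C1 | intermediate
8 | dilithium β-boryl alkoxide, dilithium salt of 2-[(1S,3S,4R)-3-bromo-4-hydroxy-4-methylcyclohexyl]-1,1-bis(4,4,5,5-tetramethyl-1,3,2-dioxaborolan-2-yl)propan-2-ol (not isolated; both epimers at the new carbinol carbon) | [Li+].[Li+].CC([O-])(C(B1OC(C)(C)C(C)(C)O1)B1OC(C)(C)C(C)(C)O1)[C@H]1CC[C@@](C)([O-])[C@@H](Br)C1 | intermediate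
9 | (1R,2S,4S)-2-bromo-1-methyl-4-[(E)-1-(4,4,5,5-tetramethyl-1,3,2-dioxaborolan-2-yl)prop-1-en-2-yl]cyclohexan-1-ol | C/C(=C\B1OC(C)(C)C(C)(C)O1)[C@H]1CC[C@@](C)(O)[C@@H](Br)C1 | intermediate
10 | (R)-(−)-linalool, (3R)-3,7-dimethylocta-1,6-dien-3-ol | C=C[C@](C)(O)CCC=C(C)C | starting material
11 | (3S,6R)-3-bromo-6-ethenyl-2,2,6-trimethyloxane | C=C[C@@]1(C)CC[C@H](Br)C(C)(C)O1 | intermediate
12 | (1R,2S,4S)-2-bromo-4-[(2E,4E)-5-[(2R,5S)-5-bromo-2,6,6-trimethyloxan-2-yl]penta-2,4-dien-2-yl]-1-methylcyclohexan-1-ol | C/C(=C\C=C\[C@@]1(C)CC[C@H](Br)C(C)(C)O1)[C@H]1CC[C@@](C)(O)[C@@H](Br)C1 | target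

**Step count and risks**
Total step count: 8. Longest linear sequence: 7 steps (steps 1–6, then step 8).

Steps most likely to fail:

Step 7 (proposed new method). Facial discrimination in the bromenium transfer may be poor, so that both C3 epimers form, and closure may leak into the 5-exo channel. The fallback uses known chemistry, sets out from 10 and comes back at 11. Shi epoxidation of the 6,7-alkene of 10 (D-fructose-derived ketone catalyst, KHSO5, K2CO3 buffer, MeCN/dimethoxymethane/H2O, 0 °C) should give, by reagent control, (3R)-5-[(2R)-3,3-dimethyloxiran-2-yl]-3-methylpent-1-en-3-ol F1. Acid-catalysed cyclisation (camphorsulfonic acid, CH2Cl2, 0 °C) opens the epoxide at its tertiary carbon in the 6-endo mode, with retention at the secondary carbinol carbon, to give (3R,6R)-6-ethenyl-2,2,6-trimethyloxan-3-ol F2, which has to be separated from the furanoid 5-exo isomer that is expected alongside it. Sulfonylation (ClCH2SO2Cl, pyridine, 0 °C) gives (3R,6R)-6-ethenyl-2,2,6-trimethyloxan-3-yl chloromethanesulfonate F3, and displacement with LiBr in DMF at 60 °C inverts C3 and delivers 11.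

Step 4. The anti-periplanar tertiary hydroxyl may take part in loss of the sulfonate (epoxide closure and reopening with retention), or E2 elimination may outrun the hindered backside attack. The fallback sets out from 4 and comes back at 5, and it removes the participating group rather than only changing conditions. The tertiary hydroxyl is silylated (TMSOTf, 2,6-lutidine, CH2Cl2, −78 °C) to give (1R,2R,5S)-2-methyl-5-(prop-1-en-2-yl)-2-[(trimethylsilyl)oxy]cyclohexyl chloromethanesulfonate F4. Displacement is then run as an ion-pair reaction in a non-ionising medium (Bu4NBr, toluene, 80 °C), which cannot pass through an epoxide, to give {[(1R,2S,4S)-2-bromo-1-methyl-4-(prop-1-en-2-yl)cyclohexyl]oxy}(trimethyl)silane F5. K2CO3 in MeOH at 25 °C removes the silyl group and returns 5.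

Step 8. Transmetalation of the hindered trisubstituted alkenylboronate may be slow compared with its homocoupling or protodeboronation, and palladium hydride re-addition may erode the diene geometry. The fallback sets out from 11 and comes back at 12. Ozonolysis of the vinyl group of 11 (O3, CH2Cl2, −78 °C; Me2S) gives (2R,5S)-5-bromo-2,6,6-trimethyloxane-2-carbaldehyde F6. Takai iodo-olefination (CrCl2, CHI3, THF, 0 °C) gives (3S,6R)-3-bromo-6-[(E)-2-iodoethenyl]-2,2,6-trimethyloxane F7. Suzuki–Miyaura coupling of F7 with 9 under zerovalent palladium (Pd(PPh3)4, aq. K3PO4, THF, 40 °C) joins the halves with retention of both alkene geometries and gives 12.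

Further compounds
F1 | step 7 | (3R)-5-[(2R)-3,3-dimethyloxiran-2-yl]-3-methylpent-1-en-3-ol | C=C[C@](C)(O)CC[C@H]1OC1(C)C
F2 | step 7 | (3R,6R)-6-ethenyl-2,2,6-trimethyloxan-3-ol | C=C[C@@]1(C)CC[C@@H](O)C(C)(C)O1
F3 | step 7 | (3R,6R)-6-ethenyl-2,2,6-trimethyloxan-3-yl chloromethanesulfonate | C=C[C@@]1(C)CC[C@@H](OS(=O)(=O)CCl)C(C)(C)O1
F4 | step 4 | (1R,2R,5S)-2-methyl-5-(prop-1-en-2-yl)-2-[(trimethylsilyl)oxy]cyclohexyl chloromethanesulfonate | CC(=C)[C@H]1CC[C@@](C)(O[Si](C)(C)C)[C@H](OS(=O)(=O)CCl)C1
F5 | step 4 | {[(1R,2S,4S)-2-bromo-1-methyl-4-(prop-1-en-2-yl)cyclohexyl]oxy}(trimethyl)silane | CC(=C)[C@H]1CC[C@@](C)(O[Si](C)(C)C)[C@@H](Br)C1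
F6 | step 8 | (2R,5S)-5-bromo-2,6,6-trimethyloxane-2-carbaldehyde | O=C[C@@]1(C)CC[C@H](Br)C(C)(C)O1
F7 | step 8 | (3S,6R)-3-bromo-6-[(E)-2-iodoethenyl]-2,2,6-trimethyloxane | I/C=C/[C@@]1(C)CC[C@H](Br)C(C)(C)O1
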